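The rate constants are made up; what happens was integrated by code.

What stands unconverted after a given time is the leftover I count with, and this is the flask.

    reagent in the reaction phase ⇌ reagent in the second phase, rate k1*([reagent in the reaction phase] - [reagent in the second phase]/K1) per volume of the first phase (K1 = 11, k1 = 0.37 min⁻¹)
    substrate + reagent in the reaction phase → target (k2 = 18 M⁻¹ min⁻¹)
    target ⇌ product in the second phase, rate k3*([target] - [product in the second phase]/K3) per volume of the first phase (K3 = 4.5, k3 = 0.0099 min⁻¹)
    target → decomposed product (k4 = 0.0077 min⁻¹)
    target ⇌ isomer of the product (K5 = 2.6, k5 = 0.033 min⁻¹)
    reagent in the reaction phase + target ⇌ idle adduct, settled at all times (K6 = 62 M⁻¹)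

substrate 20 mM; reagent in the second phase 36.0 mM; time 1.5 h; volume of the second phase over the first 1.0

- Thursday's: doubling the transfer coefficient of step 3, all else as stated
- Tuesday's: doubling the transfer coefficient of step 1, all else as stated
- Wednesday's: doubling the amount of reagent in the second phase, all else as stated

- amounts and yields of target count product in the second phase and idle adduct too
- in the second phase: reagent in the second phase, product in the second phase; everything else is in the first
- charges count per volume of the first phase; a concentration in a rate is the amount of a species over the volume of its own phase; every rate counts per litre of the first phase
- run time (flask): 1.5 h

1. the target and product in the second phase and idle adduct together standing at 1.5 h, as a percentage of the substrate charged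
2. the change that raises the amount of target and product in the second phase and idle adduct together at 1.5 h, in percent of the substrate charged most ("none" if none brings more than 2 percentage points) (Thursday's / Tuesday's / Wednesday's / none)
3. amount of target and product in the second phase and idle adduct together at 1.5 h, in percent of the substrate charged, after Tuesday's

I count turnovers: a first-order rate times the run time, so that a count well above one marks a process that has had time to finish, and a count below one marks a process still under way.

Reagent enters the reaction phase at the transfer coefficient 0.37 min⁻¹ and is consumed at 0.360 min⁻¹ by the substrate as charged. Both are far quicker than the run, so the reagent soon sits at a quasi-steady level. Balancing inflow against consumption, with equal phase volumes, gives B = 1.66 mM. The substrate therefore decays in a pseudo-first-order way, and I carry its rate κ, the rate constant of step 2 times that reagent level, which is 0.0299 min⁻¹.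

| Rung, fastest first | Rate | Turnovers in the run |
|---|---|---|
| reagent passage | 0.37 min⁻¹ | 33.3 |
| reagent consumption | 0.360 min⁻¹ | 32.4 |
| isomerisation, forward | 0.033 min⁻¹ | 2.97 |
| substrate, κ | 0.0299 min⁻¹ | 2.69 |
| uptake of target | 0.0099 min⁻¹ | 0.891 |
| decomposition | 0.0077 min⁻¹ | 0.693 |

So within minutes the reagent is at its level. Over the run the substrate goes, and isomerisation keeps pace with it, running faster than uptake, while uptake and decomposition stay under way. My leftover is exp(−N) = 6.81%, so I reckon 93.2% of the substrate converted. I expect that leftover to be too low and that conversion too high, since B uses the reagent as charged and the second phase will drain. My reckoning stops there, without a number for y.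

The forecast gives 37%, Thursday's and 38%, with 88 to 90% converted where I have 93.2%. Its ground is that “isomerisation and decomposition drain the target faster than the slow transfer to the second phase protects it”.

The simulation gives 36.9%, Thursday's with 7 percentage points against 2.9 points for Wednesday's, and 37.2%, so the forecast holds; a run would overturn its y if reagent went to 26.1 mM or substrate to 32.1 mM, where y has moved 5 points. By 0.750 h the substrate was down to 31.2% and the counted sum stood at 36.9%. From then to 1.5 h the substrate fell to 10.1% while the sum stayed at 36.9% and the isomer rose from 24.7% to 38.2%. The count read back is 2.29, less than N, with reagent at 1.43 mM below B.

For the neighbour read at 50 min, κ leaves 22.4%; the computed leftover there is 27.5%, again above the count.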